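The data come from a simulation with made-up constants; the scatter is artificial.

| flask | left-handed substrate | right-handed substrate | gas | catalyst | remark | time |
|---|---|---|---|---|---|---|
| dawn | 10 mM | 10 mM | 2.3 mM (held) | 1 mM | the very flask that is asked about, followed so far |  |
| summer | 10 mM | 10 mM | 2.3 mM (held) | 0.50 mM | run made earlier |  |
| flask | 10 mM | 10 mM | 2.3 mM (held) | 1.0 mM |  | 6.0 min |

dawn run (percent of the left-handed substrate and right-handed substrate together charged)

| time / s | right-handed substrate / % | left-handed substrate / % | left-handed product / % |
|---|---|---|---|
| 10.0 | 50.2 | 43.4 | 7.1 |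
| 15.0 | 51.2 | 39.0 | 11.9 |
| 30.0 | 50.0 | 28.3 | 22.1 |
| 50.0 | 49.2 | 14.7 | 34.1 |
| 60.0 | 50.6 | 13.8 | 39.1 |
| 80.0 | 48.8 | 7.1 | 44.3 |
| 120 | 49.6 | 2.0 | 47.3 |

summer run (percent of the left-handed substrate and right-handed substrate together charged)

| time / min | right-handed substrate / % | left-handed substrate / % | left-handed product / % |
|---|---|---|---|
| 0.500 | 48.3 | 35.9 | 15.4 |
| 0.667 | 51.6 | 30.2 | 19.1 |
| 1.00 | 50.0 | 24.0 | 26.7 |
| 1.50 | 50.8 | 16.3 | 36.7 |
| 2.50 | 49.6 | 6.0 | 45.4 |
| 4.00 | 48.1 | 3.3 | 49.6 |
| 6.00 | 47.2 | 0 | 50.4 |

(standard deviation of a reading: 1 percentage point)

- whether the excess of right-handed substrate over left-handed substrate among what is left of the two reaches 80% by 6.0 min (no / yes)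
- the highest excess of right-handed substrate over left-handed substrate among what is left of the two up to 6.0 min

- catalyst is single-handed; left-handed substrate and right-handed substrate are mirror images of each other, charged as a racemate, each of them at the stated concentration
- at the start none of the gas is in solution

Early in the dawn run, which is the asked flask followed so far, the two hands had already parted: at 10.0 s the left-handed substrate read 43.4% of the charge and the right-handed substrate 50.2%. So I followed one molecule of each hand and asked for its chance of still being there. The two were charged alike, so the ratio of those chances is left-handed over right-handed, and the excess is one minus that ratio over one plus it. The level asked for, 80.0%, then calls for a left-over-right ratio no higher than 0.111, the needed survival ratio.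

In one extreme version the dawn flask stalled straight after its last reading. At 120 s the ratio read 0.0403, lower than needed; the left-handed level wanted, 5.51%, stands 3.5 percentage points above the reading, against a scatter of 1 point. That version holds the excess at 92.2%. In the other version the left-handed substrate is wholly consumed, the ratio is zero and the excess is 100%.

The answer to the first question was yes at both ends. Between them, I carried on the pace read from 30.0 s to 80.0 s, 0.0277 s⁻¹, up to 6.0 min with the right-handed reading held. This gave a ratio of 5.28 × 10⁻⁵, so I committed to yes and a top of >99.9%. The forecast said yes and 99.9%, adding that “a small racemisation or stalling floor can't be excluded”.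

The flask gave yes, with a top of >99.9%.

    partner + catalyst + left-handed substrate → catalyst + left-handed product (k = 15900 M⁻² s⁻¹)
    partner + catalyst + right-handed substrate → catalyst + right-handed product (k = 79.8 M⁻² s⁻¹)
    partner ⇌ dormant form (K = 8.15, k = 0.0201 s⁻¹)
    partner → decomposition product (k = 7.52 × 10⁻⁵ s⁻¹)
    gas ⇌ partner, rate k5*(csat - [partner]) (kL = 0.216 s⁻¹)

The excess reached 80.0% at 1.46 min, with 49.4% of the charge still right-handed substrate. The needed survival ratio puts the left-handed substrate at that moment at 5.48% of the charge. In the summer run, with half the catalyst, the ratio read 0.121 at 2.50 min, higher than needed by 0.49 points of left-handed substrate, inside the scatter of 1 point, and 0.0686 at 4.00 min, lower.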